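The route rests on cutting the C3–C4 bond of ring C. C3 (carbinol) and C4 (ketone) form an acyloin pair, so both can be traced back to aldehyde carbons, which are both electrophilic. A SmI2 pinacol cyclization joins them in one operation: it closes the pyran ring and sets C3 and C4 relative to C2 as the 2,3-trans-3,4-cis flavan-3,4-diol. Benzylic oxidation and MOM removal then give the target. The precursor is an (R)-dialdehyde: a ring A benzaldehyde (future C4) with geranyl between two MOM ethers, whose remaining ortho oxygen (O1) carries C2 with ring B and the second aldehyde (future C3). C2 is set earlier by Mitsunobu inversion of an (S)-mandelate.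

Key step: step 12

Abbreviations: geranyl = (2E)-3,7-dimethylocta-2,6-dien-1-yl; MOM = methoxymethyl; TIPS = triisopropylsilyl. Atom and ring labels are those of the flavanone.

Assumption: in step 8 the aryl group of keto ester 14 is taken to play the role it plays in acetophenone-type substrates, so that RuCl[(R,R)-TsDPEN](p-cymene) gives the (S)-mandelate; the enantiomeric complex would be used if the first run showed the opposite sense.

Remark: the descriptor at C3 changes from S in diol 19 to R in 20 and 21 only because the substituent priorities change on oxidation; the arrangement in space is the same.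

Step 1
Reactants: 1 phloroglucinol
Product: 2 5-(triisopropylsilyloxy)benzene-1,3-diol
Conditions: TIPSCl (0.8 equiv), imidazole, DMF, 0 °C to rt
Reagents that add atoms: chlorotriisopropylsilane, CC(C)[Si](Cl)(C(C)C)C(C)C
Why: O-silylation of a phenol with a bulky silyl chloride, run with the triol in excess so that the monoether should be the main product and unreacted 1 is washed out with water.

Step 2
Reactants: 2 5-(triisopropylsilyloxy)benzene-1,3-diol
Product: 3 [3,5-bis(methoxymethoxy)phenoxy]triisopropylsilane
Conditions: MOMCl, i-Pr2NEt, CH2Cl2, 0 °C to rt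
Reagents that add atoms: chloromethyl methyl ether, COCCl
Why: Williamson-type O-alkylation of both remaining phenols with the reactive chloromethyl ether under amine base, conditions that leave the aryl silyl ether untouched.

Step 3
Reactants: 3 [3,5-bis(methoxymethoxy)phenoxy]triisopropylsilane; 4 geranyl bromide
Product: 7 [4-geranyl-3,5-bis(methoxymethoxy)phenoxy]triisopropylsilane, via aryllithium 5 (not isolated), via arylcopper 6 (not isolated)
Conditions: n-BuLi, THF, 0 °C; CuI, −20 °C; then 4, −20 °C to rt
Reagents that add atoms: none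
Why: Directed ortho-metalation should occur at C4 because that C–H lies between two chelating MOM ethers while the bulky silyl ether shields its own neighbours, and the derived arylcopper couples with the primary allylic bromide at the α-carbon (SN2 allylic substitution) with the E-alkene preserved.

Step 4
Reactants: 7 [4-geranyl-3,5-bis(methoxymethoxy)phenoxy]triisopropylsilane
Product: 8 4-geranyl-3,5-bis(methoxymethoxy)phenol
Conditions: TBAF, AcOH, THF, 0 °C
Reagents that add atoms: none
Why: Fluoride-mediated Si–O cleavage driven by the strong Si–F bond, buffered with AcOH so that the MOM ethers and the geranyl chain see neither strong base nor strong acid.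

Step 5
Reactants: 8 4-geranyl-3,5-bis(methoxymethoxy)phenol
Product: 9 3-geranyl-6-hydroxy-2,4-bis(methoxymethoxy)benzaldehyde
Conditions: MgCl2, Et3N, (CH2O)n, MeCN, 75 °C; cold aq NH4Cl work-up
Reagents that add atoms: paraformaldehyde (reacts as formaldehyde), C=O
Why: Casnati–Skattebøl ortho-formylation, in which the magnesium phenoxide directs formaldehyde to the ortho position and a second formaldehyde oxidizes the benzylic alkoxide, and since both ortho positions of 8 are equivalent only one aldehyde can form.

Step 6
Reactants: 10 5-bromo-2-methoxyphenol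
Product: 11 4-bromo-1-methoxy-2-(methoxymethoxy)benzene
Conditions: MOMCl, i-Pr2NEt, CH2Cl2, 0 °C to rt
Reagents that add atoms: chloromethyl methyl ether, COCCl
Why: Williamson-type MOM protection of the phenol, needed so that ring B carries no acidic hydroxyl in the organolithium and Mitsunobu steps.

Step 7
Reactants: 11 4-bromo-1-methoxy-2-(methoxymethoxy)benzene; 12 dimethyl oxalate
Product: 14 methyl 2-[4-methoxy-3-(methoxymethoxy)phenyl]-2-oxoacetate, via aryllithium 13 (not isolated)
Conditions: n-BuLi, THF, −78 °C; cannulated into 12 (3 equiv), THF, −78 °C; AcOH quench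
Reagents that add atoms: none
Why: Bromine–lithium exchange followed by acylation with an oxalate diester, where inverse addition into excess diester at −78 °C keeps the tetrahedral adduct intact and should stop at the α-keto ester.

Step 8
Reactants: 14 methyl 2-[4-methoxy-3-(methoxymethoxy)phenyl]-2-oxoacetate
Product: 15 methyl (2S)-2-hydroxy-2-[4-methoxy-3-(methoxymethoxy)phenyl]acetate
Conditions: RuCl[(R,R)-TsDPEN](p-cymene) (1 mol %), HCO2H/Et3N (5:2), EtOAc, rt
Reagents that add atoms: none
Why: Noyori–Ikariya asymmetric transfer hydrogenation, in which the chiral Ru–H/N–H unit delivers hydride to one face of the aryl ketone with the arene held by a C–H/π contact to the cymene ligand, setting the (S) carbinol centre.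

Step 9
Reactants: 9 3-geranyl-6-hydroxy-2,4-bis(methoxymethoxy)benzaldehyde; 15 methyl (2S)-2-hydroxy-2-[4-methoxy-3-(methoxymethoxy)phenyl]acetate
Product: 16 methyl (2R)-2-[2-formyl-4-geranyl-3,5-bis(methoxymethoxy)phenoxy]-2-[4-methoxy-3-(methoxymethoxy)phenyl]acetate
Conditions: PPh3, DIAD, THF, 0 °C to rt
Reagents that add atoms: none
Why: Mitsunobu reaction, in which the acidic phenol of 9 displaces the alkoxyphosphonium group of 15 in an SN2 event with inversion to give the (R)-aryl ether, while the adjacent ester carbonyl disfavours ionization that would erode the stereocentre.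

Step 10
Reactants: 16 methyl (2R)-2-[2-formyl-4-geranyl-3,5-bis(methoxymethoxy)phenoxy]-2-[4-methoxy-3-(methoxymethoxy)phenyl]acetate
Product: 17 (2R)-2-[4-geranyl-2-(hydroxymethyl)-3,5-bis(methoxymethoxy)phenoxy]-2-[4-methoxy-3-(methoxymethoxy)phenyl]ethanol
Conditions: i-Bu2AlH (5 equiv), CH2Cl2, −78 to −20 °C; aq KNaC4H4O6 (potassium sodium tartrate) work-up; Et3N-washed silica
Reagents that add atoms: none
Why: Hydride reduction with the Lewis-acidic, non-basic i-Bu2AlH converts ester and aldehyde to primary alcohols at low temperature without enolizing the α-aryl-α-aryloxy centre.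

Step 11
Reactants: 17 (2R)-2-[4-geranyl-2-(hydroxymethyl)-3,5-bis(methoxymethoxy)phenoxy]-2-[4-methoxy-3-(methoxymethoxy)phenyl]ethanol
Product: 18 3-geranyl-2,4-bis(methoxymethoxy)-6-[(1R)-1-[4-methoxy-3-(methoxymethoxy)phenyl]-2-oxoethoxy]benzaldehyde
Conditions: Dess–Martin periodinane, NaHCO3, CH2Cl2, 0 °C; cold filtration through Celite, used at once
Reagents that add atoms: none
Why: Dess–Martin oxidation of both primary alcohols under buffered, base-free conditions, chosen because the new α-aryl-α-aryloxy aldehyde is easily enolized, so the crude dialdehyde is kept cold and carried on immediately.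

Step 12
Reactants: 18 3-geranyl-2,4-bis(methoxymethoxy)-6-[(1R)-1-[4-methoxy-3-(methoxymethoxy)phenyl]-2-oxoethoxy]benzaldehyde
Product: 19 (2R,3S,4S)-6-geranyl-5,7-bis(methoxymethoxy)-2-[4-methoxy-3-(methoxymethoxy)phenyl]chromane-3,4-diol (2,3-trans-3,4-cis)
Conditions: SmI2 (3 equiv, 0.1 M in THF), t-BuOH (2 equiv), THF, −78 °C, slow addition of 18, no HMPA; aq NaHCO3 work-up
Reagents that add atoms: none
Why: Proposed new method: SmI2 should transfer one electron to the conjugated ring A aldehyde of 18, the more easily reduced carbonyl, and the resulting samarium-bound benzylic ketyl should add to the neighbouring aliphatic aldehyde, after which a second electron gives the trivalent samarium diolate that is protonated on work-up; in this way the C3–C4 bond joins two carbons that are both electrophilic in polar terms. The closest known reaction type is the SmI2 pinacol cyclization of 1,6-dialdehydes bearing α-alkoxy groups to cis-cyclohexane-1,2-diols, which has not been shown for an aryl aldehyde paired with an α-aryl-α-aryloxy aldehyde. Ring C closes in the 6-exo-trig mode, since the C=O that is attacked lies outside the new six-membered ring. C4 is controlled by chelation, both oxygens sitting on one samarium centre so that the 3,4-diol is cis, and C3 is controlled by the existing C2 centre, whose ring B aryl group stays pseudo-equatorial in the half-chair transition state and places the chelated C3–O bond trans to it (equatorial) with the C4–O bond pseudo-axial and away from the C5 MOM ether. The step needs chemoselectivity, namely C–C coupling faster than expulsion of the ring A aryloxide from a ketyl on the aliphatic aldehyde and faster than plain reduction, which preferential electron transfer to the aryl aldehyde, the intramolecular six-membered closure, the absence of HMPA and −78 °C are meant to secure. It also needs the C2 centre to stay intact, which the non-basic medium secures, and 2,3-trans selectivity, which the C2 aryl group secures.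

Step 13
Reactants: 19 (2R,3S,4S)-6-geranyl-5,7-bis(methoxymethoxy)-2-[4-methoxy-3-(methoxymethoxy)phenyl]chromane-3,4-diol
Product: 20 (2R,3R)-6-geranyl-3-hydroxy-5,7-bis(methoxymethoxy)-2-[4-methoxy-3-(methoxymethoxy)phenyl]chroman-4-one
Conditions: MnO2 (activated, excess), CH2Cl2, rt
Reagents that add atoms: none
Why: MnO2 should oxidize the C4 alcohol selectively because it is benzylic to the electron-rich ring A whereas the C3 alcohol is an unactivated secondary carbinol, and neither C2 nor C3 is touched.

Step 14
Reactants: 20 (2R,3R)-6-geranyl-3-hydroxy-5,7-bis(methoxymethoxy)-2-[4-methoxy-3-(methoxymethoxy)phenyl]chroman-4-one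
Product: 21 4'-O-methyldiplacol, (2R,3R)-6-geranyl-3,5,7-trihydroxy-2-(3-hydroxy-4-methoxyphenyl)chroman-4-one
Conditions: HCl (about 1 M in MeOH), rt to 40 °C
Reagents that add atoms: none
Why: Acid-catalysed acetal exchange with methanol removes all three MOM groups under conditions mild enough to spare the geranyl alkenes and the two stereocentres of the 3-hydroxyflavanone.

Compound list
1 | phloroglucinol | Oc1cc(O)cc(O)c1 | starting material
2 | 5-(triisopropylsilyloxy)benzene-1,3-diol | CC(C)[Si](Oc1cc(O)cc(O)c1)(C(C)C)C(C)C | intermediate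
3 | [3,5-bis(methoxymethoxy)phenoxy]triisopropylsilane | COCOc1cc(OCOC)cc(O[Si](C(C)C)(C(C)C)C(C)C)c1 | intermediate
4 | geranyl bromide, (2E)-1-bromo-3,7-dimethylocta-2,6-diene | BrC/C=C(\C)CCC=C(C)C | starting material
5 | aryllithium, [2,6-bis(methoxymethoxy)-4-(triisopropylsilyloxy)phenyl]lithium | [Li]c1c(OCOC)cc(O[Si](C(C)C)(C(C)C)C(C)C)cc1OCOC | intermediate
6 | arylcopper, [2,6-bis(methoxymethoxy)-4-(triisopropylsilyloxy)phenyl]copper (monovalent copper) | [Cu]c1c(OCOC)cc(O[Si](C(C)C)(C(C)C)C(C)C)cc1OCOC | intermediate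
7 | [4-geranyl-3,5-bis(methoxymethoxy)phenoxy]triisopropylsilane | COCOc1cc(O[Si](C(C)C)(C(C)C)C(C)C)cc(OCOC)c1C/C=C(\C)CCC=C(C)C | intermediate
8 | 4-geranyl-3,5-bis(methoxymethoxy)phenol | COCOc1cc(O)cc(OCOC)c1C/C=C(\C)CCC=C(C)C | intermediate
9 | 3-geranyl-6-hydroxy-2,4-bis(methoxymethoxy)benzaldehyde | O=Cc1c(O)cc(OCOC)c(C/C=C(\C)CCC=C(C)C)c1OCOC | intermediate
10 | 5-bromo-2-methoxyphenol | COc1ccc(Br)cc1O | starting material
11 | 4-bromo-1-methoxy-2-(methoxymethoxy)benzene | COCOc1cc(Br)ccc1OC | intermediate
12 | dimethyl oxalate | COC(=O)C(=O)OC | starting material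
13 | aryllithium, [4-methoxy-3-(methoxymethoxy)phenyl]lithium | [Li]c1ccc(OC)c(OCOC)c1 | intermediate
14 | methyl 2-[4-methoxy-3-(methoxymethoxy)phenyl]-2-oxoacetate | COC(=O)C(=O)c1ccc(OC)c(OCOC)c1 | intermediate
15 | methyl (2S)-2-hydroxy-2-[4-methoxy-3-(methoxymethoxy)phenyl]acetate | COc1ccc([C@@H](C(=O)OC)O)cc1OCOC | intermediate
16 | methyl (2R)-2-[2-formyl-4-geranyl-3,5-bis(methoxymethoxy)phenoxy]-2-[4-methoxy-3-(methoxymethoxy)phenyl]acetate | COc1ccc([C@H](C(=O)OC)Oc2cc(OCOC)c(C/C=C(\C)CCC=C(C)C)c(OCOC)c2C=O)cc1OCOC | intermediate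
17 | (2R)-2-[4-geranyl-2-(hydroxymethyl)-3,5-bis(methoxymethoxy)phenoxy]-2-[4-methoxy-3-(methoxymethoxy)phenyl]ethanol | COc1ccc([C@H](CO)Oc2cc(OCOC)c(C/C=C(\C)CCC=C(C)C)c(OCOC)c2CO)cc1OCOC | intermediate
18 | 3-geranyl-2,4-bis(methoxymethoxy)-6-[(1R)-1-[4-methoxy-3-(methoxymethoxy)phenyl]-2-oxoethoxy]benzaldehyde | COc1ccc([C@H](C=O)Oc2cc(OCOC)c(C/C=C(\C)CCC=C(C)C)c(OCOC)c2C=O)cc1OCOC | intermediate
19 | (2R,3S,4S)-6-geranyl-5,7-bis(methoxymethoxy)-2-[4-methoxy-3-(methoxymethoxy)phenyl]chromane-3,4-diol | COc1ccc([C@H]2Oc3cc(OCOC)c(C/C=C(\C)CCC=C(C)C)c(OCOC)c3[C@H](O)[C@@H]2O)cc1OCOC | intermediate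
20 | (2R,3R)-6-geranyl-3-hydroxy-5,7-bis(methoxymethoxy)-2-[4-methoxy-3-(methoxymethoxy)phenyl]chroman-4-one | COc1ccc([C@H]2Oc3cc(OCOC)c(C/C=C(\C)CCC=C(C)C)c(OCOC)c3C(=O)[C@@H]2O)cc1OCOC | intermediate
21 | 4'-O-methyldiplacol, (2R,3R)-6-geranyl-3,5,7-trihydroxy-2-(3-hydroxy-4-methoxyphenyl)chroman-4-one | COc1ccc([C@H]2Oc3cc(O)c(C/C=C(\C)CCC=C(C)C)c(O)c3C(=O)[C@@H]2O)cc1O | target

Total step count: 14. Longest linear sequence: 11 steps (steps 1–5, then 9–14); the ring B branch (steps 6–8) joins at step 9.

Steps most likely to fail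

1. Step 12 (Proposed new method). Electron transfer may go to the aliphatic aldehyde and lead to cleavage of the C2–O1 bond with loss of the ring A aryloxide. Either aldehyde may simply be reduced. The closure may also show poor facial control at C3. Fallback by known chemistry (chalcone epoxide route): it sets out from salicylaldehyde 9 and comes back to the route at ketone 20, bypassing steps 9–13. The phenol of 9 would be allylated (allyl bromide, K2CO3, DMF) to 6-(allyloxy)-3-geranyl-2,4-bis(methoxymethoxy)benzaldehyde F1. MeMgBr addition would give the racemic carbinol 1-[6-(allyloxy)-3-geranyl-2,4-bis(methoxymethoxy)phenyl]ethanol F2, and Dess–Martin oxidation would give 1-[6-(allyloxy)-3-geranyl-2,4-bis(methoxymethoxy)phenyl]ethanone F3. Purchased isovanillin would be protected with MOMCl and i-Pr2NEt to 4-methoxy-3-(methoxymethoxy)benzaldehyde F4. Claisen–Schmidt condensation of F3 with F4 (KOH, EtOH) would give (E)-1-[6-(allyloxy)-3-geranyl-2,4-bis(methoxymethoxy)phenyl]-3-[4-methoxy-3-(methoxymethoxy)phenyl]prop-2-en-1-one F5. Juliá–Colonna epoxidation (poly-L-leucine, urea–H2O2, DBU, THF) is a nucleophilic oxidation that attacks the enone and not the geranyl alkenes. It is expected to give [6-(allyloxy)-3-geranyl-2,4-bis(methoxymethoxy)phenyl][(2R,3S)-3-[4-methoxy-3-(methoxymethoxy)phenyl]oxiran-2-yl]methanone F6. Removal of the allyl group (Pd(PPh3)4, zerovalent palladium, morpholine) would free only the ring A oxygen that must become O1, which excludes the 8-geranyl isomer. The resulting [3-geranyl-6-hydroxy-2,4-bis(methoxymethoxy)phenyl][(2R,3S)-3-[4-methoxy-3-(methoxymethoxy)phenyl]oxiran-2-yl]methanone F7 should close onto the benzylic epoxide carbon with inversion (pyridinium p-toluenesulfonate, CH2Cl2) to give 20. C3 is retained from the epoxide and C2 is set trans to it.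

2. Step 11. The α-aryl-α-aryloxy aldehyde may enolize and lose the C2 configuration while the slower oxidation is completed. A hydroxy aldehyde formed part-way may also close to a cyclic hemiacetal and be over-oxidized. Fallback (staged oxidation through a stable intermediate): it sets out from diol 17 and comes back at dialdehyde 18. Activated MnO2 in CH2Cl2 would oxidize only the benzylic alcohol to 3-geranyl-6-[(1R)-2-hydroxy-1-[4-methoxy-3-(methoxymethoxy)phenyl]ethoxy]-2,4-bis(methoxymethoxy)benzaldehyde F8, which has no enolizable aldehyde and can be purified and stored. The remaining unhindered primary alcohol would then be oxidized alone in a short, cold Dess–Martin reaction immediately before the samarium step, so that the sensitive aldehyde exists only briefly.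

3. Step 13. MnO2 may cleave the cis-glycol C3–C4 bond back to a dialdehyde, or oxidation may run on at C3 toward the flavonol with loss of both stereocentres. Fallback (protect, then oxidize): it sets out from diol 19 and comes back at target 21. The more accessible equatorial C3 hydroxyl would be silylated (TESCl, imidazole, CH2Cl2, 0 °C) to (2R,3S,4S)-6-geranyl-5,7-bis(methoxymethoxy)-2-[4-methoxy-3-(methoxymethoxy)phenyl]-3-(triethylsilyloxy)chroman-4-ol F9. The now isolated C4 alcohol would be oxidized with Dess–Martin periodinane and NaHCO3, where neither glycol cleavage nor oxidation at C3 is possible, to (2R,3R)-6-geranyl-5,7-bis(methoxymethoxy)-2-[4-methoxy-3-(methoxymethoxy)phenyl]-3-(triethylsilyloxy)chroman-4-one F10. The methanolic HCl of step 14 would then remove the silyl group together with the three MOM groups and give 21 directly.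

Further compounds
F1 | step 12 | 6-(allyloxy)-3-geranyl-2,4-bis(methoxymethoxy)benzaldehyde | O=Cc1c(OCC=C)cc(OCOC)c(C/C=C(\C)CCC=C(C)C)c1OCOC
F2 | step 12 | 1-[6-(allyloxy)-3-geranyl-2,4-bis(methoxymethoxy)phenyl]ethanol (racemic) | CC(O)c1c(OCC=C)cc(OCOC)c(C/C=C(\C)CCC=C(C)C)c1OCOC
F3 | step 12 | 1-[6-(allyloxy)-3-geranyl-2,4-bis(methoxymethoxy)phenyl]ethanone | CC(=O)c1c(OCC=C)cc(OCOC)c(C/C=C(\C)CCC=C(C)C)c1OCOC
F4 | step 12 | 4-methoxy-3-(methoxymethoxy)benzaldehyde | COCOc1cc(C=O)ccc1OC
F5 | step 12 | (E)-1-[6-(allyloxy)-3-geranyl-2,4-bis(methoxymethoxy)phenyl]-3-[4-methoxy-3-(methoxymethoxy)phenyl]prop-2-en-1-one | COc1ccc(/C=C/C(=O)c2c(OCC=C)cc(OCOC)c(C/C=C(\C)CCC=C(C)C)c2OCOC)cc1OCOC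
F6 | step 12 | [6-(allyloxy)-3-geranyl-2,4-bis(methoxymethoxy)phenyl][(2R,3S)-3-[4-methoxy-3-(methoxymethoxy)phenyl]oxiran-2-yl]methanone | O=C(c1c(OCC=C)cc(OCOC)c(C/C=C(\C)CCC=C(C)C)c1OCOC)[C@@H]1O[C@H]1c1ccc(OC)c(OCOC)c1
F7 | step 12 | [3-geranyl-6-hydroxy-2,4-bis(methoxymethoxy)phenyl][(2R,3S)-3-[4-methoxy-3-(methoxymethoxy)phenyl]oxiran-2-yl]methanone | O=C(c1c(O)cc(OCOC)c(C/C=C(\C)CCC=C(C)C)c1OCOC)[C@@H]1O[C@H]1c1ccc(OC)c(OCOC)c1
F8 | step 11 | 3-geranyl-6-[(1R)-2-hydroxy-1-[4-methoxy-3-(methoxymethoxy)phenyl]ethoxy]-2,4-bis(methoxymethoxy)benzaldehyde | COc1ccc([C@H](CO)Oc2cc(OCOC)c(C/C=C(\C)CCC=C(C)C)c(OCOC)c2C=O)cc1OCOC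
F9 | step 13 | (2R,3S,4S)-6-geranyl-5,7-bis(methoxymethoxy)-2-[4-methoxy-3-(methoxymethoxy)phenyl]-3-(triethylsilyloxy)chroman-4-ol | COc1ccc([C@H]2Oc3cc(OCOC)c(C/C=C(\C)CCC=C(C)C)c(OCOC)c3[C@H](O)[C@@H]2O[Si](CC)(CC)CC)cc1OCOC
F10 | step 13 | (2R,3R)-6-geranyl-5,7-bis(methoxymethoxy)-2-[4-methoxy-3-(methoxymethoxy)phenyl]-3-(triethylsilyloxy)chroman-4-one | COc1ccc([C@H]2Oc3cc(OCOC)c(C/C=C(\C)CCC=C(C)C)c(OCOC)c3C(=O)[C@@H]2O[Si](CC)(CC)CC)cc1OCOC
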